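**Retrosynthetic overview**
- The hydroquinone is unveiled last (dimethyl ether → quinone → hydroquinone). The C12 ketone comes from a prenyl carbinol made by allylboration of a C12 enal and cross-metathesis with 2-methyl-2-butene, after the C5 acetate is in place.
- C1–C2 bond: Negishi coupling of a benzylzinc (from 4-methoxy-2-methylphenol) with an (E)-vinyl iodide from zirconium-catalysed carboalumination of a homopropargylic silyl ether, which fixes the 2E alkene.
- The alkyne is the one-carbon homologue of a β-silyloxy aldehyde obtained from a (3S)-β-hydroxy ester.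
- The only stereocenter (C5) is set by ketoreductase reduction of an achiral unsaturated β-keto ester built from geranyl acetate, whose skeleton supplies the 6E and 10E alkenes and, after SeO2 oxidation, the C12 oxygen.
- No ring is formed in the route; the arene is carried in from the phenol starting material.

TBSO = tert-butyldimethylsilyloxy. From the coupling product on, the chain is numbered from the benzylic carbon (C1) as in the target.

Assumption: a ketoreductase that reduces the β-keto ester of step 7 to the 3S alcohol is available from a commercial screening panel (such panels hold enantiocomplementary enzymes for β-keto esters).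

**Route**

Step 1
Reactants: 1 geranyl acetate, (2E)-3,7-dimethylocta-2,6-dien-1-yl acetate
Product: 2 (2E,6E)-8-hydroxy-3,7-dimethylocta-2,6-dien-1-yl acetate
Conditions: SeO2 (0.2 equiv), t-BuOOH (3 equiv), salicylic acid (0.1 equiv), CH2Cl2, rt, 24 h
Reagents that add atoms: selenium dioxide SeO2 (catalytic oxygen carrier), O=[Se]=O; tert-butyl hydroperoxide (terminal oxygen source), CC(C)(C)OO
Why: Riley allylic oxidation (ene reaction then [2,3]-sigmatropic shift) hydroxylates the (E)-methyl of the electron-rich terminal alkene, while the 2,3-alkene is deactivated by the allylic acetate.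

Step 2
Reactants: 2 (2E,6E)-8-hydroxy-3,7-dimethylocta-2,6-dien-1-yl acetate
Product: 3 (2E,6E)-8-TBSO-3,7-dimethylocta-2,6-dien-1-yl acetate
Conditions: TBSCl, imidazole, DMF, 0 °C → rt
Reagents that add atoms: tert-butyldimethylsilyl chloride, CC(C)(C)[Si](C)(C)Cl
Why: Silyl ether protection of the primary allylic alcohol masks the future C12 oxygen through the organometallic steps.

Step 3
Reactants: 3 (2E,6E)-8-TBSO-3,7-dimethylocta-2,6-dien-1-yl acetate
Product: 4 (2E,6E)-8-TBSO-3,7-dimethylocta-2,6-dien-1-ol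
Conditions: K2CO3 (0.2 equiv), MeOH, rt
Reagents that add atoms: none
Why: Base-catalysed transesterification (methanolysis) removes the acetate without touching the silyl ether.

Step 4
Reactants: 4 (2E,6E)-8-TBSO-3,7-dimethylocta-2,6-dien-1-ol
Product: 5 (2E,6E)-8-TBSO-3,7-dimethylocta-2,6-dienal
Conditions: MnO2 (15 equiv), CH2Cl2, rt
Reagents that add atoms: none
Why: MnO2 allylic oxidation gives the enal chemoselectively with retention of the E geometry.

Step 5
Reactants: 5 (2E,6E)-8-TBSO-3,7-dimethylocta-2,6-dienal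
Product: 6 (2E,6E)-8-TBSO-3,7-dimethylocta-2,6-dienoic acid
Conditions: NaClO2, NaH2PO4, 2-methyl-2-butene, t-BuOH/H2O, 0 °C → rt
Reagents that add atoms: sodium chlorite NaClO2, [Na+].[O-]Cl=O
Why: Pinnick oxidation converts the enal to the acid under buffered conditions, with the scavenger protecting the alkenes and the silyl ether surviving.

Step 6
Reactants: 6 (2E,6E)-8-TBSO-3,7-dimethylocta-2,6-dienoic acid
Product: 9 ethyl (4E,8E)-10-TBSO-5,9-dimethyl-3-oxodeca-4,8-dienoate, via acyl imidazolide 7 (not isolated), via magnesium acylmalonate chelate 8 (not isolated)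
Conditions: 1,1'-carbonyldiimidazole, THF, rt; then KO2CCH2CO2Et, MgCl2, Et3N, MeCN/THF, rt → 45 °C; cold 1 M HCl work-up
Reagents that add atoms: ethyl potassium malonate (CH2CO2Et unit), CCOC(=O)CC(=O)[O-].[K+]
Why: Masamune–Brooks C-acylation of the magnesium malonate half-ester by the acyl imidazolide, followed by decarboxylation on acidification, gives the β-keto ester under near-neutral conditions that keep the 4E alkene intact.

Step 7
Reactants: 9 ethyl (4E,8E)-10-TBSO-5,9-dimethyl-3-oxodeca-4,8-dienoate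
Product: 10 ethyl (3S,4E,8E)-10-TBSO-3-hydroxy-5,9-dimethyldeca-4,8-dienoate
Conditions: ketoreductase (KRED, NADPH-dependent, 3S-selective hit from a panel), NADP+ (cat.), i-PrOH (15 vol%), DMSO (5 vol%), 0.1 M potassium phosphate buffer pH 7.0, 30 °C, 24 h
Reagents that add atoms: none
Why: The ketoreductase (an alcohol dehydrogenase of the oxidoreductase class) delivers hydride from NADPH to one face of the 3-keto group inside its chiral active site, setting C3 as S (the future C5 of the target) by biocatalytic asymmetric reduction, with isopropanol regenerating the cofactor.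

Step 8
Reactants: 10 ethyl (3S,4E,8E)-10-TBSO-3-hydroxy-5,9-dimethyldeca-4,8-dienoate
Product: 11 ethyl (3S,4E,8E)-3,10-bis-TBSO-5,9-dimethyldeca-4,8-dienoate
Conditions: TBSCl, imidazole, DMF, rt
Reagents that add atoms: tert-butyldimethylsilyl chloride, CC(C)(C)[Si](C)(C)Cl
Why: Silyl ether protection of the secondary allylic alcohol blocks retro-aldol and alkoxide chemistry in the following steps and does not touch the stereocenter.

Step 9
Reactants: 11 ethyl (3S,4E,8E)-3,10-bis-TBSO-5,9-dimethyldeca-4,8-dienoate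
Product: 12 (3S,4E,8E)-3,10-bis-TBSO-5,9-dimethyldeca-4,8-dienal
Conditions: i-Bu2AlH (1.1 equiv), CH2Cl2, −78 °C; MeOH, then aq. potassium sodium tartrate KNaC4H4O6
Reagents that add atoms: none
Why: Partial hydride reduction at low temperature stops at the aluminium hemiacetal, which releases the aldehyde on work-up, and the β-silyloxy stereocenter is unaffected.

Step 10
Reactants: 12 (3S,4E,8E)-3,10-bis-TBSO-5,9-dimethyldeca-4,8-dienal
Product: 13 (4S,5E,9E)-4,11-bis-TBSO-6,10-dimethylundeca-5,9-dien-1-yne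
Conditions: dimethyl (1-diazo-2-oxopropyl)phosphonate, K2CO3, MeOH, 0 °C → rt
Reagents that add atoms: Ohira–Bestmann reagent (terminal alkyne carbon), CC(=O)C(=[N+]=[N-])P(=O)(OC)OC
Why: Seyferth–Gilbert homologation with the Ohira–Bestmann reagent turns the aldehyde into the terminal alkyne under mild carbonate conditions that leave the β-stereocenter alone.

Step 11
Reactants: 13 (4S,5E,9E)-4,11-bis-TBSO-6,10-dimethylundeca-5,9-dien-1-yne
Product: 15 (1E,4S,5E,9E)-4,11-bis-TBSO-1-iodo-2,6,10-trimethylundeca-1,5,9-triene, via alkenyldimethylalane 14 (not isolated)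
Conditions: AlMe3 (3 equiv), Cp2ZrCl2 (0.3 equiv), CH2Cl2, 0 °C → rt, 12 h; then I2, THF, −30 → 0 °C
Reagents that add atoms: trimethylaluminium AlMe3 (methyl group), C[Al](C)C; iodine, II
Why: Negishi zirconium-catalysed carboalumination adds methyl and aluminium syn across the terminal alkyne with methyl on the internal carbon, and iodinolysis with retention gives the (E)-vinyl iodide, fixing the 2E trisubstituted alkene of the target.

Step 12
Reactants: 16 4-methoxy-2-methylphenol
Product: 17 2-hydroxy-5-methoxy-3-methylbenzaldehyde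
Conditions: MgCl2, Et3N, (CH2O)n, MeCN, reflux; 1 M HCl work-up
Reagents that add atoms: formaldehyde (from paraformaldehyde), C=O
Why: Magnesium phenoxide-directed ortho-formylation (Casnati–Skattebøl) is specific for the single free ortho position of the phenol.

Step 13
Reactants: 17 2-hydroxy-5-methoxy-3-methylbenzaldehyde
Product: 18 2,5-dimethoxy-3-methylbenzaldehyde
Conditions: MeI, K2CO3, DMF, rt
Reagents that add atoms: iodomethane, CI
Why: Williamson O-methylation of the phenoxide gives the robust hydroquinone dimethyl ether.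

Step 14
Reactants: 18 2,5-dimethoxy-3-methylbenzaldehyde
Product: 19 (2,5-dimethoxy-3-methylphenyl)methanol
Conditions: NaBH4, MeOH, 0 °C
Reagents that add atoms: none
Why: Hydride reduction of the aryl aldehyde to the benzylic alcohol is clean and chemoselective.

Step 15
Reactants: 19 (2,5-dimethoxy-3-methylphenyl)methanol
Product: 20 1-(chloromethyl)-2,5-dimethoxy-3-methylbenzene
Conditions: SOCl2, CH2Cl2, 0 °C → rt
Reagents that add atoms: thionyl chloride, O=S(Cl)Cl
Why: The electron-rich benzylic alcohol is converted to the chloride through its chlorosulfite (nucleophilic substitution).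

Step 16
Reactants: 20 1-(chloromethyl)-2,5-dimethoxy-3-methylbenzene; 15 (1E,4S,5E,9E)-4,11-bis-TBSO-1-iodo-2,6,10-trimethylundeca-1,5,9-triene
Product: 22 (2E,5S,6E,10E)-5,12-bis-TBSO-1-(2,5-dimethoxy-3-methylphenyl)-3,7,11-trimethyldodeca-2,6,10-triene, via benzylzinc chloride 21 (not isolated)
Conditions: Zn dust, LiCl, THF, rt, 3 h; then 15, Pd(PPh3)4 (5 mol%), THF, rt → 45 °C
Reagents that add atoms: none
Why: LiCl-promoted zinc insertion gives the benzylzinc chloride, and its Negishi cross-coupling with the vinyl iodide under zerovalent palladium catalysis proceeds with retention of alkene geometry and tolerates the silyl ethers.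

Step 17
Reactants: 22 (2E,5S,6E,10E)-5,12-bis-TBSO-1-(2,5-dimethoxy-3-methylphenyl)-3,7,11-trimethyldodeca-2,6,10-triene
Product: 23 (2E,5S,6E,10E)-1-(2,5-dimethoxy-3-methylphenyl)-3,7,11-trimethyldodeca-2,6,10-triene-5,12-diol
Conditions: Bu4NF (3 equiv), THF, 0 °C → rt
Reagents that add atoms: none
Why: Fluoride-mediated desilylation removes both silyl ethers at once, and nothing in the molecule is base- or fluoride-sensitive at this stage.

Step 18
Reactants: 23 (2E,5S,6E,10E)-1-(2,5-dimethoxy-3-methylphenyl)-3,7,11-trimethyldodeca-2,6,10-triene-5,12-diol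
Product: 24 (2E,6E,8S,10E)-12-(2,5-dimethoxy-3-methylphenyl)-8-hydroxy-2,6,10-trimethyldodeca-2,6,10-trienal
Conditions: TEMPO (0.1 equiv), PhI(OAc)2 (1.1 equiv), CH2Cl2, rt
Reagents that add atoms: none
Why: TEMPO/PhI(OAc)2 oxidation through the bulky oxoammonium salt is selective for the primary allylic alcohol over the hindered secondary one and gives the (E)-enal without over-oxidation.

Step 19
Reactants: 24 (2E,6E,8S,10E)-12-(2,5-dimethoxy-3-methylphenyl)-8-hydroxy-2,6,10-trimethyldodeca-2,6,10-trienal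
Product: 25 (2E,5S,6E,10E)-1-(2,5-dimethoxy-3-methylphenyl)-3,7,11-trimethyl-12-oxododeca-2,6,10-trien-5-yl acetate
Conditions: Ac2O, pyridine, DMAP (cat.), CH2Cl2, 0 °C → rt
Reagents that add atoms: acetic anhydride, CC(=O)OC(C)=O
Why: DMAP-catalysed acylation installs the C5 acetate with retention because the C–O bond of the stereocenter is not broken.

Step 20
Reactants: 25 (2E,5S,6E,10E)-1-(2,5-dimethoxy-3-methylphenyl)-3,7,11-trimethyl-12-oxododeca-2,6,10-trien-5-yl acetate
Product: 26 (2E,5S,6E,10E,12RS)-1-(2,5-dimethoxy-3-methylphenyl)-12-hydroxy-3,7,11-trimethylpentadeca-2,6,10,14-tetraen-5-yl acetate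
Conditions: allylB(pin) (2 equiv), CH2Cl2 (1 M), rt, 36 h; aq. NaHCO3 work-up
Reagents that add atoms: allylboronic acid pinacol ester, C=CCB1OC(C)(C)C(C)(C)O1
Why: Uncatalysed allylboration through a six-membered chair transition state is chemoselective for the aldehyde over the acetate and adds 1,2 to the enal; the new C12 carbinol forms as both epimers, which does not matter because it is oxidised in step 22.

Step 21
Reactants: 26 (2E,5S,6E,10E,12RS)-1-(2,5-dimethoxy-3-methylphenyl)-12-hydroxy-3,7,11-trimethylpentadeca-2,6,10,14-tetraen-5-yl acetate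
Product: 27 (2E,5S,6E,10E,12RS)-1-(2,5-dimethoxy-3-methylphenyl)-12-hydroxy-3,7,11,15-tetramethylhexadeca-2,6,10,14-tetraen-5-yl acetate
Conditions: second-generation Grubbs catalyst RuCl2(=CHPh)(PCy3)(H2IMes) (5 mol%), 2-methyl-2-butene/CH2Cl2 1:1, 40 °C, sealed tube
Reagents that add atoms: 2-methyl-2-butene (isopropylidene unit), CC=C(C)C
Why: Olefin cross-metathesis of the monosubstituted alkene with excess 2-methyl-2-butene installs the prenyl terminus with loss of propene, while the trisubstituted alkenes of the chain react far more slowly with the ruthenium carbene.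

Step 22
Reactants: 27 (2E,5S,6E,10E,12RS)-1-(2,5-dimethoxy-3-methylphenyl)-12-hydroxy-3,7,11,15-tetramethylhexadeca-2,6,10,14-tetraen-5-yl acetate
Product: 28 (2E,5S,6E,10E)-1-(2,5-dimethoxy-3-methylphenyl)-3,7,11,15-tetramethyl-12-oxohexadeca-2,6,10,14-tetraen-5-yl acetate
Conditions: Dess–Martin periodinane (1.3 equiv), pyridine, CH2Cl2, 0 °C → rt
Reagents that add atoms: none
Why: Dess–Martin oxidation converts the carbinol to the ketone under buffered, non-basic conditions, so the 14,15-alkene does not move into conjugation and both C12 epimers converge on one compound.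

Step 23
Reactants: 28 (2E,5S,6E,10E)-1-(2,5-dimethoxy-3-methylphenyl)-3,7,11,15-tetramethyl-12-oxohexadeca-2,6,10,14-tetraen-5-yl acetate
Product: 29 (2E,5S,6E,10E)-3,7,11,15-tetramethyl-1-(5-methyl-3,6-dioxocyclohexa-1,4-dien-1-yl)-12-oxohexadeca-2,6,10,14-tetraen-5-yl acetate
Conditions: (NH4)2Ce(NO3)6 (2.5 equiv), MeCN/H2O 2:1, 0 °C, 15 min
Reagents that add atoms: water, O
Why: Oxidative demethylation of the hydroquinone dimethyl ether (single-electron oxidation of the arene, attack of water, loss of methanol) gives the quinone within minutes at 0 °C, which the allylic acetate and the isolated alkenes tolerate.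

Step 24
Reactants: 29 (2E,5S,6E,10E)-3,7,11,15-tetramethyl-1-(5-methyl-3,6-dioxocyclohexa-1,4-dien-1-yl)-12-oxohexadeca-2,6,10,14-tetraen-5-yl acetate
Product: 30 (2E,5S,6E,10E)-1-(2,5-dihydroxy-3-methylphenyl)-3,7,11,15-tetramethyl-12-oxohexadeca-2,6,10,14-tetraen-5-yl acetate (CNP0186948.1)
Conditions: aq. Na2S2O4, EtOAc/H2O, rt, 10 min, argon
Reagents that add atoms: none
Why: Dithionite reduction of the quinone gives the hydroquinone under neutral two-phase conditions that leave the acetate, the enone and the stereocenter untouched.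

**Compound list**

1 | geranyl acetate, (2E)-3,7-dimethylocta-2,6-dien-1-yl acetate | CC(=O)OC/C=C(\C)CCC=C(C)C | starting material
2 | (2E,6E)-8-hydroxy-3,7-dimethylocta-2,6-dien-1-yl acetate | CC(=O)OC/C=C(\C)CC/C=C(\C)CO | intermediate
3 | (2E,6E)-8-[(tert-butyldimethylsilyl)oxy]-3,7-dimethylocta-2,6-dien-1-yl acetate | CC(=O)OC/C=C(\C)CC/C=C(\C)CO[Si](C)(C)C(C)(C)C | intermediate
4 | (2E,6E)-8-[(tert-butyldimethylsilyl)oxy]-3,7-dimethylocta-2,6-dien-1-ol | OC/C=C(\C)CC/C=C(\C)CO[Si](C)(C)C(C)(C)C | intermediate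
5 | (2E,6E)-8-[(tert-butyldimethylsilyl)oxy]-3,7-dimethylocta-2,6-dienal | O=C/C=C(\C)CC/C=C(\C)CO[Si](C)(C)C(C)(C)C | intermediate
6 | (2E,6E)-8-[(tert-butyldimethylsilyl)oxy]-3,7-dimethylocta-2,6-dienoic acid | OC(=O)/C=C(\C)CC/C=C(\C)CO[Si](C)(C)C(C)(C)C | intermediate
7 | acyl imidazolide, (2E,6E)-8-[(tert-butyldimethylsilyl)oxy]-1-(1H-imidazol-1-yl)-3,7-dimethylocta-2,6-dien-1-one | O=C(/C=C(\C)CC/C=C(\C)CO[Si](C)(C)C(C)(C)C)n1ccnc1 | intermediate
8 | magnesium acylmalonate chelate, magnesium enolate-carboxylate of (4E,8E)-10-[(tert-butyldimethylsilyl)oxy]-2-(ethoxycarbonyl)-5,9-dimethyl-3-oxodeca-4,8-dienoic acid | CCOC(=O)C(C(=O)[O-])=C([O-])/C=C(\C)CC/C=C(\C)CO[Si](C)(C)C(C)(C)C.[Mg+2] | intermediate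
9 | ethyl (4E,8E)-10-[(tert-butyldimethylsilyl)oxy]-5,9-dimethyl-3-oxodeca-4,8-dienoate | CCOC(=O)CC(=O)/C=C(\C)CC/C=C(\C)CO[Si](C)(C)C(C)(C)C | intermediate
10 | ethyl (3S,4E,8E)-10-[(tert-butyldimethylsilyl)oxy]-3-hydroxy-5,9-dimethyldeca-4,8-dienoate | O[C@H](/C=C(\C)CC/C=C(\C)CO[Si](C)(C)C(C)(C)C)CC(=O)OCC | intermediate
11 | ethyl (3S,4E,8E)-3,10-bis[(tert-butyldimethylsilyl)oxy]-5,9-dimethyldeca-4,8-dienoate | CC(C)(C)[Si](C)(C)O[C@H](/C=C(\C)CC/C=C(\C)CO[Si](C)(C)C(C)(C)C)CC(=O)OCC | intermediate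
12 | (3S,4E,8E)-3,10-bis[(tert-butyldimethylsilyl)oxy]-5,9-dimethyldeca-4,8-dienal | CC(C)(C)[Si](C)(C)O[C@H](/C=C(\C)CC/C=C(\C)CO[Si](C)(C)C(C)(C)C)CC=O | intermediate
13 | (4S,5E,9E)-4,11-bis[(tert-butyldimethylsilyl)oxy]-6,10-dimethylundeca-5,9-dien-1-yne | CC(C)(C)[Si](C)(C)O[C@H](/C=C(\C)CC/C=C(\C)CO[Si](C)(C)C(C)(C)C)CC#C | intermediate
14 | alkenyldimethylalane, [(1E,4S,5E,9E)-4,11-bis[(tert-butyldimethylsilyl)oxy]-2,6,10-trimethylundeca-1,5,9-trien-1-yl]dimethylalane | CC(C)(C)[Si](C)(C)O[C@H](/C=C(\C)CC/C=C(\C)CO[Si](C)(C)C(C)(C)C)C/C(C)=C/[Al](C)C | intermediate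
15 | (1E,4S,5E,9E)-4,11-bis[(tert-butyldimethylsilyl)oxy]-1-iodo-2,6,10-trimethylundeca-1,5,9-triene | CC(C)(C)[Si](C)(C)O[C@H](/C=C(\C)CC/C=C(\C)CO[Si](C)(C)C(C)(C)C)C/C(C)=C/I | intermediate
16 | 4-methoxy-2-methylphenol | COc1ccc(O)c(C)c1 | starting material
17 | 2-hydroxy-5-methoxy-3-methylbenzaldehyde | COc1cc(C)c(O)c(C=O)c1 | intermediate
18 | 2,5-dimethoxy-3-methylbenzaldehyde | COc1cc(C)c(OC)c(C=O)c1 | intermediate
19 | (2,5-dimethoxy-3-methylphenyl)methanol | COc1cc(C)c(OC)c(CO)c1 | intermediate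
20 | 1-(chloromethyl)-2,5-dimethoxy-3-methylbenzene | COc1cc(C)c(OC)c(CCl)c1 | intermediate
21 | benzylzinc chloride, (2,5-dimethoxy-3-methylbenzyl)zinc chloride | COc1cc(C)c(OC)c(C[Zn]Cl)c1 | intermediate
22 | (2E,5S,6E,10E)-5,12-bis[(tert-butyldimethylsilyl)oxy]-1-(2,5-dimethoxy-3-methylphenyl)-3,7,11-trimethyldodeca-2,6,10-triene | CC(C)(C)[Si](C)(C)O[C@H](/C=C(\C)CC/C=C(\C)CO[Si](C)(C)C(C)(C)C)C/C(C)=C/Cc1cc(OC)cc(C)c1OC | intermediate
23 | (2E,5S,6E,10E)-1-(2,5-dimethoxy-3-methylphenyl)-3,7,11-trimethyldodeca-2,6,10-triene-5,12-diol | O[C@H](/C=C(\C)CC/C=C(\C)CO)C/C(C)=C/Cc1cc(OC)cc(C)c1OC | intermediate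
24 | (2E,6E,8S,10E)-12-(2,5-dimethoxy-3-methylphenyl)-8-hydroxy-2,6,10-trimethyldodeca-2,6,10-trienal | O[C@H](/C=C(\C)CC/C=C(\C)C=O)C/C(C)=C/Cc1cc(OC)cc(C)c1OC | intermediate
25 | (2E,5S,6E,10E)-1-(2,5-dimethoxy-3-methylphenyl)-3,7,11-trimethyl-12-oxododeca-2,6,10-trien-5-yl acetate | CC(=O)O[C@H](/C=C(\C)CC/C=C(\C)C=O)C/C(C)=C/Cc1cc(OC)cc(C)c1OC | intermediate
26 | (2E,5S,6E,10E,12RS)-1-(2,5-dimethoxy-3-methylphenyl)-12-hydroxy-3,7,11-trimethylpentadeca-2,6,10,14-tetraen-5-yl acetate (both C12 epimers) | CC(=O)O[C@H](/C=C(\C)CC/C=C(\C)C(O)CC=C)C/C(C)=C/Cc1cc(OC)cc(C)c1OC | intermediate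
27 | (2E,5S,6E,10E,12RS)-1-(2,5-dimethoxy-3-methylphenyl)-12-hydroxy-3,7,11,15-tetramethylhexadeca-2,6,10,14-tetraen-5-yl acetate (both C12 epimers) | CC(=O)O[C@H](/C=C(\C)CC/C=C(\C)C(O)CC=C(C)C)C/C(C)=C/Cc1cc(OC)cc(C)c1OC | intermediate
28 | (2E,5S,6E,10E)-1-(2,5-dimethoxy-3-methylphenyl)-3,7,11,15-tetramethyl-12-oxohexadeca-2,6,10,14-tetraen-5-yl acetate | CC(=O)O[C@H](/C=C(\C)CC/C=C(\C)C(=O)CC=C(C)C)C/C(C)=C/Cc1cc(OC)cc(C)c1OC | intermediate
29 | (2E,5S,6E,10E)-3,7,11,15-tetramethyl-1-(5-methyl-3,6-dioxocyclohexa-1,4-dien-1-yl)-12-oxohexadeca-2,6,10,14-tetraen-5-yl acetate | CC(=O)O[C@H](/C=C(\C)CC/C=C(\C)C(=O)CC=C(C)C)C/C(C)=C/CC1=CC(=O)C=C(C)C1=O | intermediate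
30 | (2E,5S,6E,10E)-1-(2,5-dihydroxy-3-methylphenyl)-3,7,11,15-tetramethyl-12-oxohexadeca-2,6,10,14-tetraen-5-yl acetate (CNP0186948.1) | CC(=O)O[C@H](/C=C(\C)CC/C=C(\C)C(=O)CC=C(C)C)C/C(C)=C/Cc1cc(O)cc(C)c1O | target

**Step count and risks**

Total step count: 24. Longest linear sequence: 20 steps (1 → 30 through steps 1–11 and 16–24); the four-step arene branch (steps 12–15) joins at step 16.

The three steps most likely to fail, each with its fallback:

- **Step 7 (ketoreductase reduction).** The lipophilic dienyl β-keto ester 9 may be poorly accepted or reduced with low ee. The fallback sets the same stereocenter by chemical asymmetric catalysis and sets out from aldehyde 5. A Lewis-base-catalysed Mukaiyama acetate aldol (SiCl4, 5 mol% of the chiral bisphosphoramide enantiomer that gives the 3S adduct, 1-(tert-butyldimethylsilyloxy)-1-methoxyethene, CH2Cl2, −78 °C) gives methyl (3S,4E,8E)-10-[(tert-butyldimethylsilyl)oxy]-3-hydroxy-5,9-dimethyldeca-4,8-dienoate F1. Silylation (TBSCl, imidazole) gives methyl (3S,4E,8E)-3,10-bis[(tert-butyldimethylsilyl)oxy]-5,9-dimethyldeca-4,8-dienoate F2. Reduction with i-Bu2AlH at −78 °C comes back to the route at aldehyde 12.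

- **Step 21 (cross-metathesis on the polyene).** The ruthenium carbene may attack the internal trisubstituted alkenes or isomerise the skipped dienes. The fallback avoids metathesis and sets out from enal 25. Allylboration with the tertiary boronate 2-(2-methylbut-3-en-2-yl)-4,4,5,5-tetramethyl-1,3,2-dioxaborolane (CH2Cl2, rt → 40 °C) proceeds with allylic transposition through the chair transition state and delivers the linear prenyl carbinol directly, replacing steps 20 and 21. It comes back to the route at compound 27 and makes no compound outside the list (F0).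

- **Step 23 (oxidative demethylation next to the skipped enone).** The β,γ-unsaturated enone may isomerise or be oxidised at its doubly activated CH2 in the acidic tetravalent-cerium medium. The fallback changes the order and sets out from carbinol 27. Oxidation with (NH4)2Ce(NO3)6 first gives the quinone carbinol (2E,5S,6E,10E,12RS)-12-hydroxy-3,7,11,15-tetramethyl-1-(5-methyl-3,6-dioxocyclohexa-1,4-dien-1-yl)hexadeca-2,6,10,14-tetraen-5-yl acetate F3. Dess–Martin oxidation of its C12 carbinol then comes back to the route at quinone 29, so the sensitive enone is formed only after the cerium step.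

**Further compounds**
F1 | step 7 | methyl (3S,4E,8E)-10-[(tert-butyldimethylsilyl)oxy]-3-hydroxy-5,9-dimethyldeca-4,8-dienoate | O[C@H](/C=C(\C)CC/C=C(\C)CO[Si](C)(C)C(C)(C)C)CC(=O)OC
F2 | step 7 | methyl (3S,4E,8E)-3,10-bis[(tert-butyldimethylsilyl)oxy]-5,9-dimethyldeca-4,8-dienoate | CC(C)(C)[Si](C)(C)O[C@H](/C=C(\C)CC/C=C(\C)CO[Si](C)(C)C(C)(C)C)CC(=O)OC
F0 | step 21 | none | none
F3 | step 23 | (2E,5S,6E,10E,12RS)-12-hydroxy-3,7,11,15-tetramethyl-1-(5-methyl-3,6-dioxocyclohexa-1,4-dien-1-yl)hexadeca-2,6,10,14-tetraen-5-yl acetate | CC(=O)O[C@H](/C=C(\C)CC/C=C(\C)C(O)CC=C(C)C)C/C(C)=C/CC1=CC(=O)C=C(C)C1=O
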